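**Analysis of the target**

Target 39 (CNP0320218.1) is a eudesmane-type trans-decalin. Ring A (C1–C5, C10) holds the C3=C4 double bond with the C15 methyl on C4, ring B (C5–C10) is saturated, and the fusion carbon C10 is quaternary and carries the free hydroxymethyl group C14. There are six stereocentres, (1R,2S,5R,7S,9S,10S). If the face of C14 is called α, the senecioyloxy group on C1 and the acetoxy group on C2 are cis to each other and α, H-5 is β (trans fusion), and the isopropenyl group on C7 and the acetoxy group on C9 are both β and axial, 1,3-diaxial to each other and to H-5. The sensitive groups are the allylic acetate at C2, the conjugated senecioate, the isopropenyl group and the free neopentyl alcohol, which lies 1,3 to two esters and can accept an acyl group; late hydrogenation, dissolving metals, strong acid and strong base are therefore excluded. The hard points are the absolute configuration of quaternary C10 (flanked by oxygenated C1 and C9 and by C5), a cis-diol on the more hindered α face, two axial groups on ring B, and three esters of two kinds on hindered secondary alcohols next to an unprotected primary one. The strategy rests on C10 being the 4-position of a cyclohexa-2,5-dienone: its two enone arms (the future C1=C2 and C4=C5, ketone at C3) are enantiotopic, and a chain on C10 that already has C9 as a ketone and ends in the C6 aldehyde can be joined to C5 of one arm. That closes ring B and makes C10 a stereocentre in one catalytic step.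

**Retrosynthetic reasoning**

Esters and the C14 hydroxyl (39 ⇐ 38 ⇐ 37 ⇐ 35 ⇐ 34). The primary alcohol is kept silylated to the last step because it would otherwise be acylated first and would attract acyl groups from O-1 and O-9. The C9 acetate is placed while O-1 and O-2 are tied up as an acetonide (34). The diol 35 is then differentiated by the position of its oxygens: O-2 is pseudoaxial and allylic, O-1 equatorial and neopentyl, so an orthoester opening puts the acetate on O-2 (37) and leaves O-1 for the senecioate (38).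

C7–C11 bond and the C9 carbinol (34 ⇐ 33 ⇐ 32 ⇐ 31). Cutting the isopropenyl group from C7 leads to the ring B enone 31, whose carbonyl is the C9 ketone carried from the key step. Conjugate addition to a trans-fused cyclohexenone is axial, which is what the 7β group needs. The ketone reduction must then give the axial 9β alcohol; the syn-axial C7 substituent blocks the other trajectory.

Ring B enone (31 ⇐ 29 ⇐ 28 ⇐ 27). C9 is carried through the ring A chemistry as a pivalate and returns to the ketone level only when no other carbonyl or enolisable centre is left, so the dehydrogenation to 31 has a single possible regiochemistry.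

C5–H and the C3=C4 bond (27 ⇐ 26 ⇐ 25 ⇐ 24). The ring closure creates C5 with H-5 on the α face, the wrong one. Base equilibration through the C6 ketone was not adopted: with sp2 carbons next to both fusion atoms the cis and trans triketones should be close in energy, so a clean inversion cannot be counted on. Instead C5 is made trigonal and rebuilt. The enone 24 is reduced to the 3α allylic alcohol 25, and palladium-catalysed hydrogenolysis of its formate 26 delivers hydride to C5 on the face opposite the leaving group. One stereospecific step thus gives the trans fusion and the C3=C4 bond.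

C1–O and C2–O bonds (24 ⇐ 23 ⇐ 22 ⇐ 20). The cis-diol is taken back to the C1=C2 bond of the cross-conjugated dienone 20. At this stage it is the only alkene that can be osmylated (C4=C5 is a tetrasubstituted enone bond), which avoids the regiochemical problem of oxidising a ring A diene. The α face is the hindered one, so the free C14 hydroxyl is used to deliver the oxidant.

C4–C15 bond and the C4=C5 bond (20 ⇐ 18 ⇐ 17 ⇐ 16). The methyl group is introduced by enolate alkylation of the enone 16, which can enolise only towards C4. Dehydrogenation of 18 then gives 20. The silyl-ethyl ether is removed between these two operations (17 to 18), before the acid-sensitive dienone exists.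

C6 oxygen and the C9 mask (16 ⇐ 15 ⇐ 14 ⇐ 13 ⇐ 12). The three carbonyl groups of 12 are told apart in the first step after the ring closure: both saturated ketones are reduced while the enone stays (13). The less hindered C6 carbinol is removed by radical deoxygenation (14, 15), and the neopentyl C9 carbinol is esterified (16). This leaves one enolisable carbonyl group for the ring A steps and later one hydrogen-bond donor for the directed oxidation.

Key disconnection (12 ⇐ 11). The C5–C6 bond is cut. In 11 the carbons C6–C9 form an acyl chain on the prochiral C10 of a dienone. The forward reaction must turn the aldehyde carbon into an acyl anion equivalent, add it to one of two enantiotopic β carbons, and do so without cleaving the C9–C10 bond, whose loss would aromatise the ring.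

Precursor (11 ⇐ 10 ⇐ 9 ⇐ 6 + 7; 6 ⇐ 4 ⇐ 1 + 2). The dienone comes from a 1,4-cyclohexadiene by oxidation of its doubly allylic CH2. The diene with its quaternary carbon comes from reductive alkylation of 1 with 2, which installs C14 already protected. The acyl chain is attached through the Weinreb amide 6 and the Grignard reagent of 7. No stereochemistry is needed before the key step.

**Alternatives that were turned down**

Alternative 1: Both rings are cut at once, across C1–C2 and C5–C10. This leads to the acyclic trienone A1, a 5-acyl dioxinone whose chain ends in an (E,E)-1-acetoxy-3-methyl diene. Forward, an intramolecular Diels–Alder reaction of the diene (C2–C5) with the dioxinone double bond (C1=C10) would give the tricyclic dioxanone A2.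
- For it: one step makes rings A and B, the quaternary centre, the C3=C4 bond with its methyl group, the C2 acetate and the C1 oxygen. The dioxinone ring fixes O-1 cis to C14, a trans fusion can result directly, and the C9 ketone is ready for the isopropenyl addition. In bond economy and in ring A functionality it is clearly stronger than the chosen route, which spends about a dozen operations on what A2 already contains.
- Against it: the dienophile is a trisubstituted vinylogous carbonate and only moderately activated. Several diastereomeric transition states compete, and the C2 acetate and H-5 must both end up correctly relative to C14. A1, with an enol acetate and an E-trisubstituted diene, is not trivial to assemble. A2 is racemic unless a chiral acetal or catalyst is added, so absolute control of C10 is not built in.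
- Comparison: the chosen strategy offers a catalytic absolute step on an achiral precursor made in five standard operations, and a ring closure whose relative outcome follows from geometry.

Alternative 2: Only ring B is cut, at C9–C10. This leads to the selenoester A3, a chiral-pool-derived cyclohexenone with the C1,C2-diol already present as an acetonide, a tetrasubstituted C5=C10 enone and a four-carbon acyl radical precursor on C5. Forward, the C9 acyl radical would add to the β carbon C10 and give the trans-fused diketone A4.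
- For it: the absolute configuration comes from the chiral pool, and attack anti to the C1 oxygen should set C10 correctly. No dihydroxylation is needed, and the C4 ketone is a good handle for the methyl group and the C3=C4 bond. On ring A oxygenation and absolute stereochemistry it is stronger than the chosen route.
- Against it: the quaternary centre must be forged in the ring closure itself, at a fully substituted β carbon. That is slow for an acyl radical, and closure at C5 to a five-membered ring or simple reduction can compete. H-5 is set by hydrogen-atom transfer to an α-keto radical without a clear bias. A3 needs a long elaboration of the chiral-pool material to a tetrasubstituted enone.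
- Comparison: the chosen route makes the quaternary carbon by alkylating a symmetric dienolate before any ring closure and asks the key step only to choose between two arms.

Alternative 3: This cuts the C7–C11 bond, not the decalin. The isopropenyl group is traced to the 2-bromoallyl ether A5 of an axial C9 alcohol in a decalin with a C6=C7 double bond. Forward, the C11 vinyl radical would add to C7 and close the bridged ether A6; reductive cleavage of its allylic C–O bond would then reveal the isopropenyl group and the C9 hydroxyl.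
- For it: the tether guarantees that the C7 substituent is cis to O-9 and axial, independent of reagent approach. On the C7/C9 relationship it is stronger than the chosen route, whose C9 reduction after the conjugate addition is one of its less certain steps.
- Against it: it presupposes the complete trans-decalin with quaternary C10, the ring A functionality, a 9β alcohol and a C6=C7 alkene. It therefore says nothing about how the skeleton and its absolute configuration arise. It spends three operations on one C–C bond, and the final reductive cleavage must spare the allylic C2–O bond of ring A.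
- Comparison: in the chosen route the C9 ketone, which the key step supplies at no cost, gives the axial isopropenyl group in one conjugate addition.

Key step: step 6

Remark on locants: eudesmane numbering is used for all bicyclic compounds (ring A C1–C5 and C10, ring B C5–C10, C14 on C10, C15 on C4); α is the face that carries C14, β the opposite face.
Remark on step 6: the sense of induction of the triazolium salt is assumed by analogy with oxygen-tethered substrates; if the carbon-tethered case selects the other arm, the mirror-image salt is used and nothing else changes.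
Remark on transient centres: the carbinol carbons C6 and C9 formed in step 7 and the methine C4 formed in step 11 are created without control, are written without descriptor (ξ), and disappear in steps 9, 21 and 13.

**Route**

Step 1
Reactants: 1 benzoic acid; 2 2-(trimethylsilyl)ethoxymethyl chloride
Product: 4 1-{[2-(trimethylsilyl)ethoxy]methyl}cyclohexa-2,5-diene-1-carboxylic acid, via dilithium dienediolate 3 (not isolated)
Conditions: Li (3.2 equiv), NH3(l)/THF, −78 °C; NH3 removed; 2 (2.2 equiv), THF, −78 → 0 °C; 1 M HCl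
Reagents that add atoms: none
Why: Birch reductive alkylation: dissolving-metal reduction of lithium benzoate stops at the dienediolate 3, which is alkylated at C1 (the future C10) by the chloromethyl ether; ammonia is removed first so that it does not consume the electrophile, and the symmetric product has no stereocentre.

Step 2
Reactants: 4 1-{[2-(trimethylsilyl)ethoxy]methyl}cyclohexa-2,5-diene-1-carboxylic acid
Product: 6 N-methoxy-N-methyl-1-{[2-(trimethylsilyl)ethoxy]methyl}cyclohexa-2,5-diene-1-carboxamide, via acid chloride 5 (not isolated)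
Conditions: (COCl)2, DMF (cat.), CH2Cl2, 0 °C → rt; then MeNH(OMe)·HCl, pyridine, 0 °C → rt
Reagents that add atoms: N,O-dimethylhydroxylamine hydrochloride, CNOC.Cl
Why: Weinreb amide formation through the acid chloride, chosen because the carboxyl group sits on a quaternary carbon where direct couplings are slow; the silyl-ethyl ether and the skipped diene tolerate the brief exposure to HCl.

Step 3
Reactants: 6 N-methoxy-N-methyl-1-{[2-(trimethylsilyl)ethoxy]methyl}cyclohexa-2,5-diene-1-carboxamide; 7 2-(2-bromoethyl)-1,3-dioxolane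
Product: 9 3-(1,3-dioxolan-2-yl)-1-(1-{[2-(trimethylsilyl)ethoxy]methyl}cyclohexa-2,5-dien-1-yl)propan-1-one, via Grignard reagent 8 (not isolated)
Conditions: 7, Mg, THF, 25 °C; then 6, THF, 0 °C → rt; aq. NH4Cl
Reagents that add atoms: none
Why: Weinreb ketone synthesis: the chelated tetrahedral adduct survives until work-up, so the C9 ketone forms without over-addition; the dioxolane carries C6 as a latent aldehyde.

Step 4
Reactants: 9 3-(1,3-dioxolan-2-yl)-1-(1-{[2-(trimethylsilyl)ethoxy]methyl}cyclohexa-2,5-dien-1-yl)propan-1-one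
Product: 10 4-[3-(1,3-dioxolan-2-yl)propanoyl]-4-{[2-(trimethylsilyl)ethoxy]methyl}cyclohexa-2,5-dien-1-one
Conditions: (C5H5NH)2Cr2O7, t-BuOOH, Celite, benzene, rt
Reagents that add atoms: tert-butyl hydroperoxide, CC(C)(C)OO
Why: Allylic oxidation of the doubly allylic CH2 (chromium/hydroperoxide) gives the cross-conjugated dienone; the ring carbon para to it is quaternary, so neither aromatisation nor a regiochemical alternative exists.

Step 5
Reactants: 10 4-[3-(1,3-dioxolan-2-yl)propanoyl]-4-{[2-(trimethylsilyl)ethoxy]methyl}cyclohexa-2,5-dien-1-one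
Product: 11 4-oxo-4-(4-oxo-1-{[2-(trimethylsilyl)ethoxy]methyl}cyclohexa-2,5-dien-1-yl)butanal
Conditions: 1 M HCl, THF, 0 °C → rt
Reagents that add atoms: water, O
Why: Acid-catalysed acetal hydrolysis; dilute acid at or below room temperature is used because stronger acid would invite dienone–phenol rearrangement of the 4-acyl dienone and furan formation from the 1,4-keto aldehyde; 11 is used without storage.

Step 6
Reactants: 11 4-oxo-4-(4-oxo-1-{[2-(trimethylsilyl)ethoxy]methyl}cyclohexa-2,5-dien-1-yl)butanal
Product: 12 (5S,10R)-cis-fused 10-{[2-(trimethylsilyl)ethoxy]methyl}decal-1-ene-3,6,9-trione (H-5 α)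
Conditions: (5aS,10bR)-2-(pentafluorophenyl)-5a,10b-dihydro-4H,6H-indeno[2,1-b][1,2,4]triazolo[4,3-d][1,4]oxazin-2-ium tetrafluoroborate (10 mol %), KN(SiMe3)2 (10 mol %), toluene, 23 °C
Reagents that add atoms: none
Why: Intramolecular asymmetric Stetter reaction: the triazolylidene adds to the C6 aldehyde, proton transfer gives the Breslow intermediate (an acyl anion equivalent), this adds to C5 of one enone arm, and proton transfer to C4 with loss of the carbene leaves the C6 ketone. The closest known reaction type is the carbene-catalysed Stetter desymmetrisation of 4,4-disubstituted cyclohexa-2,5-dienones with aminoindanol-derived triazolium salts, best developed for oxygen tethers; here the tether is all-carbon and contains the C9 ketone. Ring B closes in the 6-exo-trig mode (C6 onto C5, with C4=C5 exocyclic to the new ring). C10 becomes stereogenic because only one of the two enantiotopic arms is attacked, and this choice is made by the chiral carbene alone. C5 is set by the tether: the chain hangs from C10 and reaches C5 only on its own face, so C5–C6 is cis to C10–C9 and H-5 falls on the C14 face (cis fusion); this centre is erased in step 13 and need not be correct. The step needs enantiotopic-group selectivity, chemoselectivity for the aldehyde over two ketones, and cyclisation in preference to intermolecular acyloin chemistry. Only an aldehyde can form a Breslow intermediate, the short tether with an sp2 C9 favours cyclisation, and a weak non-nucleophilic base in an aprotic solvent keeps nucleophiles away from the C9 carbonyl, whose cleavage from C10 would aromatise the ring.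

Step 7
Reactants: 12 (5S,10R)-cis-fused 10-{[2-(trimethylsilyl)ethoxy]methyl}decal-1-ene-3,6,9-trione
Product: 13 6ξ,9ξ-dihydroxy-10-{[2-(trimethylsilyl)ethoxy]methyl}-5α-H-decal-1-en-3-one
Conditions: NaBH4, MeOH/CH2Cl2 (1:1), −78 → −30 °C
Reagents that add atoms: none
Why: Chemoselective borohydride reduction: at low temperature in methanol/dichloromethane saturated ketones react much faster than conjugated enones, so C6 and C9 become carbinols and the ring A enone stays; both carbinol centres are temporary.

Step 8
Reactants: 13 6ξ,9ξ-dihydroxy-10-{[2-(trimethylsilyl)ethoxy]methyl}-5α-H-decal-1-en-3-one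
Product: 14 9ξ-hydroxy-6ξ-[(phenoxycarbonothioyl)oxy]-10-{[2-(trimethylsilyl)ethoxy]methyl}-5α-H-decal-1-en-3-one
Conditions: PhOC(S)Cl (1.1 equiv), pyridine, DMAP (cat.), CH2Cl2, 0 °C
Reagents that add atoms: O-phenyl chlorothionoformate, S=C(Cl)Oc1ccccc1
Why: Site-selective thioacylation: the C6 hydroxyl (its neighbour C5 is a methine) reacts far faster than the neopentyl C9 hydroxyl next to quaternary C10.

Step 9
Reactants: 14 9ξ-hydroxy-6ξ-[(phenoxycarbonothioyl)oxy]-10-{[2-(trimethylsilyl)ethoxy]methyl}-5α-H-decal-1-en-3-one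
Product: 15 9ξ-hydroxy-10-{[2-(trimethylsilyl)ethoxy]methyl}-5α-H-decal-1-en-3-one
Conditions: Bu3SnH, AIBN (cat.), toluene, 90 °C
Reagents that add atoms: none
Why: Barton–McCombie deoxygenation: the stannyl radical adds to C=S, the C6–O bond fragments and the secondary C6 radical abstracts hydrogen; the enone offers this radical no favourable cyclisation.

Step 10
Reactants: 15 9ξ-hydroxy-10-{[2-(trimethylsilyl)ethoxy]methyl}-5α-H-decal-1-en-3-one
Product: 16 9ξ-pivaloyloxy-10-{[2-(trimethylsilyl)ethoxy]methyl}-5α-H-decal-1-en-3-one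
Conditions: t-BuCOCl, pyridine, DMAP, 50 °C
Reagents that add atoms: pivaloyl chloride, CC(C)(C)C(Cl)=O
Why: Acylation masks the C9 oxygen: a pivalate has no α-hydrogen and resists amide bases, and with C9 esterified the C14 hydroxyl is later the only hydrogen-bond donor for the directed osmylation.

Step 11
Reactants: 16 9ξ-pivaloyloxy-10-{[2-(trimethylsilyl)ethoxy]methyl}-5α-H-decal-1-en-3-one
Product: 17 4ξ-methyl-9ξ-pivaloyloxy-10-{[2-(trimethylsilyl)ethoxy]methyl}-5α-H-decal-1-en-3-one
Conditions: LiN(i-Pr)2, THF, −78 °C; MeI, −78 → −30 °C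
Reagents that add atoms: iodomethane, CI
Why: Kinetic enolate alkylation: the enone can be deprotonated only at C4 (C10 is quaternary and C9 is no longer a ketone), so methylation is regiospecific; the C4 configuration is irrelevant because C4 becomes sp2 in step 13.

Step 12
Reactants: 17 4ξ-methyl-9ξ-pivaloyloxy-10-{[2-(trimethylsilyl)ethoxy]methyl}-5α-H-decal-1-en-3-one
Product: 18 10-(hydroxymethyl)-4ξ-methyl-9ξ-pivaloyloxy-5α-H-decal-1-en-3-one
Conditions: BF3·OEt2, CH2Cl2, 0 °C
Reagents that add atoms: none
Why: Lewis-acid cleavage of the 2-(trimethylsilyl)ethyl ether (fluoride attack at silicon, loss of ethene) frees the C14 hydroxyl needed as directing group; it is done before the acid-sensitive cross-conjugated dienone exists.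

Step 13
Reactants: 18 10-(hydroxymethyl)-4ξ-methyl-9ξ-pivaloyloxy-5α-H-decal-1-en-3-one
Product: 20 10α-(hydroxymethyl)-4-methyl-9ξ-pivaloyloxydecala-1,4-dien-3-one, via bis(trimethylsilyl) dienol ether 19 (not isolated)
Conditions: Me3SiCl, LiN(i-Pr)2 (2.3 equiv), THF, −78 °C; then Pd(OAc)2 (1.1 equiv), MeCN, rt; aq. citric acid
Reagents that add atoms: none
Why: Saegusa–Ito oxidation: internal-quench silylation gives dienol ether 19 (the C14 alkoxide is silylated at once, which prevents loss of formaldehyde), and Pd(OAc)2 introduces the C4=C5 bond by β-hydride elimination of H-5. This erases the C5 and C4 stereocentres and leaves a dienone whose only osmylation-prone alkene is C1=C2.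

Step 14
Reactants: 20 10α-(hydroxymethyl)-4-methyl-9ξ-pivaloyloxydecala-1,4-dien-3-one
Product: 22 1α,2α-dihydroxy-10α-(hydroxymethyl)-4-methyl-9ξ-pivaloyloxydecal-4-en-3-one, via osmate ester 21 (not isolated)
Conditions: OsO4 (1.05 equiv), TMEDA (1.1 equiv), CH2Cl2, −78 °C; then HCl, MeOH, rt
Reagents that add atoms: osmium tetroxide, O=[Os](=O)(=O)=O
Why: Hydroxyl-directed dihydroxylation with the OsO4·TMEDA complex: the homoallylic C14 hydroxyl hydrogen-bonds to the oxo ligands of the amine-bound reagent and delivers it to the α face of C1=C2, against the steric preference. The tetrasubstituted C4=C5 enone bond is inert, and neutral low-temperature conditions avoid retro-aldol loss of formaldehyde from 20.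

Step 15
Reactants: 22 1α,2α-dihydroxy-10α-(hydroxymethyl)-4-methyl-9ξ-pivaloyloxydecal-4-en-3-one
Product: 23 10α-(hydroxymethyl)-1α,2α-isopropylidenedioxy-4-methyl-9ξ-pivaloyloxydecal-4-en-3-one
Conditions: Me2C(OMe)2, PPTS (cat.), acetone, rt
Reagents that add atoms: 2,2-dimethoxypropane, COC(C)(C)OC
Why: Acetonide formation under thermodynamic control: the cis-1,2-diol closes to the five-membered dioxolane in preference to a six-membered ring through O-14.

Step 16
Reactants: 23 10α-(hydroxymethyl)-1α,2α-isopropylidenedioxy-4-methyl-9ξ-pivaloyloxydecal-4-en-3-one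
Product: 24 10α-[(tert-butyldiphenylsilyloxy)methyl]-1α,2α-isopropylidenedioxy-4-methyl-9ξ-pivaloyloxydecal-4-en-3-one
Conditions: t-BuPh2SiCl, imidazole, DMF, rt
Reagents that add atoms: tert-butyl(chloro)diphenylsilane, CC(C)(C)[Si](Cl)(c1ccccc1)c1ccccc1
Why: Silylation of the primary hydroxyl; the tert-butyldiphenylsilyl ether survives the later acidic, basic and organometallic steps and is removed last.

Step 17
Reactants: 24 10α-[(tert-butyldiphenylsilyloxy)methyl]-1α,2α-isopropylidenedioxy-4-methyl-9ξ-pivaloyloxydecal-4-en-3-one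
Product: 25 10α-[(tert-butyldiphenylsilyloxy)methyl]-1α,2α-isopropylidenedioxy-4-methyl-9ξ-pivaloyloxydecal-4-en-3α-ol
Conditions: NaBH4, CeCl3·7H2O, MeOH, −78 °C
Reagents that add atoms: none
Why: Luche reduction: 1,2-hydride addition from the β face, anti to the pseudoaxial C2–O bond and the acetonide and along the axial trajectory, places the new hydroxyl α (cis to O-2 and C14), as in borohydride reductions of steroidal 4-en-3-ones.

Step 18
Reactants: 25 10α-[(tert-butyldiphenylsilyloxy)methyl]-1α,2α-isopropylidenedioxy-4-methyl-9ξ-pivaloyloxydecal-4-en-3α-ol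
Product: 26 10α-[(tert-butyldiphenylsilyloxy)methyl]-1α,2α-isopropylidenedioxy-4-methyl-9ξ-pivaloyloxydecal-4-en-3α-yl formate
Conditions: HCO2H, DCC, DMAP (cat.), CH2Cl2, 0 °C → rt
Reagents that add atoms: formic acid, OC=O
Why: Steglich-type formylation with retention at C3; the small formyl group can be placed on the hindered allylic alcohol.

Step 19
Reactants: 26 10α-[(tert-butyldiphenylsilyloxy)methyl]-1α,2α-isopropylidenedioxy-4-methyl-9ξ-pivaloyloxydecal-4-en-3α-yl formate
Product: 27 trans-fused 10α-[(tert-butyldiphenylsilyloxy)methyl]-1α,2α-isopropylidenedioxy-4-methyl-5β-H-decal-3-en-9ξ-yl pivalate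
Conditions: Pd(OAc)2 (10 mol %), PBu3 (10 mol %), 1,4-dioxane, 60 °C
Reagents that add atoms: none
Why: Tsuji–Mandai hydrogenolysis of an allylic formate: zerovalent palladium ionises the C3 formate with inversion (metal on the β face), the bound formate loses CO2, and hydride passes from palladium to the more substituted allyl terminus C5 on the β face. This sets H-5 trans to C14 and moves the double bond to C3=C4 in one stereospecific step, as in the formation of trans ring junctions from 3-formyloxy-4-ene steroids; the acetonide oxygen at C2 is a poor leaving group and stays.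

Step 20
Reactants: 27 trans-fused 10α-[(tert-butyldiphenylsilyloxy)methyl]-1α,2α-isopropylidenedioxy-4-methyl-5β-H-decal-3-en-9ξ-yl pivalate
Product: 28 10α-[(tert-butyldiphenylsilyloxy)methyl]-1α,2α-isopropylidenedioxy-4-methyl-5β-H-decal-3-en-9ξ-ol
Conditions: i-Bu2AlH, CH2Cl2, −78 °C; aq. potassium sodium tartrate
Reagents that add atoms: none
Why: Reductive ester cleavage with an aluminium hydride removes the hindered pivalate without touching acetonide, silyl ether or alkene.

Step 21
Reactants: 28 10α-[(tert-butyldiphenylsilyloxy)methyl]-1α,2α-isopropylidenedioxy-4-methyl-5β-H-decal-3-en-9ξ-ol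
Product: 29 10α-[(tert-butyldiphenylsilyloxy)methyl]-1α,2α-isopropylidenedioxy-4-methyl-5β-H-decal-3-en-9-one
Conditions: Dess–Martin periodinane, NaHCO3, CH2Cl2, rt
Reagents that add atoms: none
Why: Dess–Martin oxidation of the hindered secondary alcohol under buffered conditions; both C9 epimers converge on one ketone.

Step 22
Reactants: 29 10α-[(tert-butyldiphenylsilyloxy)methyl]-1α,2α-isopropylidenedioxy-4-methyl-5β-H-decal-3-en-9-one
Product: 31 10α-[(tert-butyldiphenylsilyloxy)methyl]-1α,2α-isopropylidenedioxy-4-methyl-5β-H-decala-3,7-dien-9-one, via trimethylsilyl enol ether 30 (not isolated)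
Conditions: LiN(i-Pr)2, Me3SiCl, THF, −78 °C; then Pd(OAc)2 (1.05 equiv), MeCN, rt
Reagents that add atoms: none
Why: Saegusa–Ito oxidation: C8 is the only enolisable position of the C9 ketone (C10 is quaternary), so the C7=C8 enone forms without regiochemical choice.

Step 23
Reactants: 31 10α-[(tert-butyldiphenylsilyloxy)methyl]-1α,2α-isopropylidenedioxy-4-methyl-5β-H-decala-3,7-dien-9-one
Product: 32 10α-[(tert-butyldiphenylsilyloxy)methyl]-7β-isopropenyl-1α,2α-isopropylidenedioxy-4-methyl-5β-H-decal-3-en-9-one
Conditions: CH2=C(CH3)MgBr, CuBr·SMe2 (20 mol %), THF, −78 → −40 °C; aq. NH4Cl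
Reagents that add atoms: isopropenylmagnesium bromide, C=C(C)[Mg]Br
Why: Copper-catalysed conjugate addition of a Grignard reagent: the nucleophile adds to C7 along the axial trajectory through a chair-like enolate, on the β face trans to the equatorial C5–C4 bond and opposite the axial C14 group, which gives the axial 7β-isopropenyl group; the C3=C4 bond is not an acceptor.

Step 24
Reactants: 32 10α-[(tert-butyldiphenylsilyloxy)methyl]-7β-isopropenyl-1α,2α-isopropylidenedioxy-4-methyl-5β-H-decal-3-en-9-one
Product: 33 10α-[(tert-butyldiphenylsilyloxy)methyl]-7β-isopropenyl-1α,2α-isopropylidenedioxy-4-methyl-5β-H-decal-3-en-9β-ol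
Conditions: Li[HB(s-Bu)3], THF, −78 → 0 °C; H2O
Reagents that add atoms: none
Why: Ketone reduction with a bulky trialkylborohydride: the axial (β) approach to C9 is blocked by the syn-axial isopropenyl group at C7 and by H-5, so hydride enters equatorially and the hydroxyl becomes axial (9β), cis to the isopropenyl group.

Step 25
Reactants: 33 10α-[(tert-butyldiphenylsilyloxy)methyl]-7β-isopropenyl-1α,2α-isopropylidenedioxy-4-methyl-5β-H-decal-3-en-9β-ol
Product: 34 10α-[(tert-butyldiphenylsilyloxy)methyl]-7β-isopropenyl-1α,2α-isopropylidenedioxy-4-methyl-5β-H-decal-3-en-9β-yl acetate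
Conditions: Ac2O, DMAP, Et3N, CH2Cl2, 40 °C
Reagents that add atoms: acetic anhydride, CC(=O)OC(C)=O
Why: DMAP-catalysed acetylation of the hindered axial alcohol; no other hydroxyl is free.

Step 26
Reactants: 34 10α-[(tert-butyldiphenylsilyloxy)methyl]-7β-isopropenyl-1α,2α-isopropylidenedioxy-4-methyl-5β-H-decal-3-en-9β-yl acetate
Product: 35 9β-acetoxy-10α-[(tert-butyldiphenylsilyloxy)methyl]-7β-isopropenyl-4-methyl-5β-H-decal-3-ene-1α,2α-diol
Conditions: AcOH/H2O (4:1), 45 °C
Reagents that add atoms: none
Why: Mild acid hydrolysis of the acetonide; the conditions are too weak to ionise the allylic C2–O bond, hydrate the isopropenyl group or cleave the silyl ether.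

Step 27
Reactants: 35 9β-acetoxy-10α-[(tert-butyldiphenylsilyloxy)methyl]-7β-isopropenyl-4-methyl-5β-H-decal-3-ene-1α,2α-diol
Product: 37 2α,9β-diacetoxy-10α-[(tert-butyldiphenylsilyloxy)methyl]-7β-isopropenyl-4-methyl-5β-H-decal-3-en-1α-ol, via cyclic orthoacetate 36 (not isolated)
Conditions: MeC(OMe)3, PPTS (cat.), CH2Cl2, rt; then AcOH/H2O (4:1), rt
Reagents that add atoms: trimethyl orthoacetate, CC(OC)(OC)OC; water, O
Why: Regioselective monoacetylation through a cyclic orthoester: acid hydrolysis of the orthoacetate of a cis-diol on a six-membered ring opens to the axial ester, here the pseudoaxial allylic O-2, and leaves the equatorial O-1 free.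

Step 28
Reactants: 37 2α,9β-diacetoxy-10α-[(tert-butyldiphenylsilyloxy)methyl]-7β-isopropenyl-4-methyl-5β-H-decal-3-en-1α-ol
Product: 38 2α,9β-diacetoxy-10α-[(tert-butyldiphenylsilyloxy)methyl]-7β-isopropenyl-4-methyl-5β-H-decal-3-en-1α-yl 3-methylbut-2-enoate
Conditions: Me2C=CHCOCl, pyridine, DMAP, CH2Cl2, 0 → 25 °C
Reagents that add atoms: 3-methylbut-2-enoyl chloride, CC(C)=CC(Cl)=O
Why: Acylation with the acid chloride under nucleophilic catalysis; pyridine without a trialkylamine limits vinylketene formation and thus deconjugation of the senecioyl unit, and low temperature limits acetyl migration from O-2 to O-1.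

Step 29
Reactants: 38 2α,9β-diacetoxy-10α-[(tert-butyldiphenylsilyloxy)methyl]-7β-isopropenyl-4-methyl-5β-H-decal-3-en-1α-yl 3-methylbut-2-enoate
Product: 39 (1R,2S,5R,7S,9S,10S)-2,9-diacetoxy-14-hydroxyeudesma-3,11-dien-1-yl 3-methylbut-2-enoate
Conditions: HF·pyridine, pyridine, THF, 0 °C → rt
Reagents that add atoms: none
Why: Fluoride-mediated desilylation under buffered acidic conditions; the esters, the allylic acetate and the alkenes are untouched, and base-induced 1,3-acyl migration to O-14 is avoided.

**Compound list**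

1 | benzoic acid | OC(=O)c1ccccc1 | starting material
2 | 2-(trimethylsilyl)ethoxymethyl chloride | C[Si](C)(C)CCOCCl | starting material
3 | dilithium (cyclohexa-2,5-dien-1-ylidene)methanediolate | [Li+].[Li+].[O-]C([O-])=C1C=CCC=C1 | intermediate (not isolated)
4 | 1-{[2-(trimethylsilyl)ethoxy]methyl}cyclohexa-2,5-diene-1-carboxylic acid | OC(=O)C1(COCC[Si](C)(C)C)C=CCC=C1 | intermediate
5 | 1-{[2-(trimethylsilyl)ethoxy]methyl}cyclohexa-2,5-diene-1-carbonyl chloride | ClC(=O)C1(COCC[Si](C)(C)C)C=CCC=C1 | intermediate (not isolated)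
6 | N-methoxy-N-methyl-1-{[2-(trimethylsilyl)ethoxy]methyl}cyclohexa-2,5-diene-1-carboxamide | CON(C)C(=O)C1(COCC[Si](C)(C)C)C=CCC=C1 | intermediate
7 | 2-(2-bromoethyl)-1,3-dioxolane | BrCCC1OCCO1 | starting material
8 | [2-(1,3-dioxolan-2-yl)ethyl]magnesium bromide | Br[Mg]CCC1OCCO1 | intermediate (not isolated)
9 | 3-(1,3-dioxolan-2-yl)-1-(1-{[2-(trimethylsilyl)ethoxy]methyl}cyclohexa-2,5-dien-1-yl)propan-1-one | O=C(CCC1OCCO1)C2(COCC[Si](C)(C)C)C=CCC=C2 | intermediate
10 | 4-[3-(1,3-dioxolan-2-yl)propanoyl]-4-{[2-(trimethylsilyl)ethoxy]methyl}cyclohexa-2,5-dien-1-one | O=C(CCC1OCCO1)C2(COCC[Si](C)(C)C)C=CC(=O)C=C2 | intermediate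
11 | 4-oxo-4-(4-oxo-1-{[2-(trimethylsilyl)ethoxy]methyl}cyclohexa-2,5-dien-1-yl)butanal | O=CCCC(=O)C1(COCC[Si](C)(C)C)C=CC(=O)C=C1 | intermediate
12 | (5S,10R)-cis-fused 10-{[2-(trimethylsilyl)ethoxy]methyl}decal-1-ene-3,6,9-trione | C1CC(=O)[C@@]2(COCC[Si](C)(C)C)[C@@H](C1=O)CC(=O)C=C2 | intermediate
13 | 6ξ,9ξ-dihydroxy-10-{[2-(trimethylsilyl)ethoxy]methyl}-5α-H-decal-1-en-3-one | C1CC(O)[C@@]2(COCC[Si](C)(C)C)[C@@H](C1O)CC(=O)C=C2 | intermediate
14 | 9ξ-hydroxy-6ξ-[(phenoxycarbonothioyl)oxy]-10-{[2-(trimethylsilyl)ethoxy]methyl}-5α-H-decal-1-en-3-one | C1CC(O)[C@@]2(COCC[Si](C)(C)C)[C@@H](C1OC(=S)Oc3ccccc3)CC(=O)C=C2 | intermediate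
15 | 9ξ-hydroxy-10-{[2-(trimethylsilyl)ethoxy]methyl}-5α-H-decal-1-en-3-one | C1CC(O)[C@@]2(COCC[Si](C)(C)C)[C@@H](C1)CC(=O)C=C2 | intermediate
16 | 9ξ-pivaloyloxy-10-{[2-(trimethylsilyl)ethoxy]methyl}-5α-H-decal-1-en-3-one | C1CC(OC(=O)C(C)(C)C)[C@@]2(COCC[Si](C)(C)C)[C@@H](C1)CC(=O)C=C2 | intermediate
17 | 4ξ-methyl-9ξ-pivaloyloxy-10-{[2-(trimethylsilyl)ethoxy]methyl}-5α-H-decal-1-en-3-one | C1CC(OC(=O)C(C)(C)C)[C@@]2(COCC[Si](C)(C)C)[C@@H](C1)C(C)C(=O)C=C2 | intermediate
18 | 10-(hydroxymethyl)-4ξ-methyl-9ξ-pivaloyloxy-5α-H-decal-1-en-3-one | C1CC(OC(=O)C(C)(C)C)[C@@]2(CO)[C@@H](C1)C(C)C(=O)C=C2 | intermediate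
19 | 4-methyl-9ξ-pivaloyloxy-3-(trimethylsilyloxy)-10-[(trimethylsilyloxy)methyl]-5α-H-decala-1,3-diene | C1CC(OC(=O)C(C)(C)C)[C@@]2(CO[Si](C)(C)C)[C@@H](C1)C(C)=C(O[Si](C)(C)C)C=C2 | intermediate (not isolated)
20 | 10α-(hydroxymethyl)-4-methyl-9ξ-pivaloyloxydecala-1,4-dien-3-one | C1CC(OC(=O)C(C)(C)C)[C@@]2(CO)C(C1)=C(C)C(=O)C=C2 | intermediate
21 | 1α,2α-osmate ester of 22 with dioxo(TMEDA)osmium | C1CC(OC(=O)C(C)(C)C)[C@@]2(CO)C(C1)=C(C)C(=O)[C@H](O[Os-2]3(=O)(=O)([N+](C)(C)CC[N+]3(C)C)O4)[C@@H]24 | intermediate (not isolated)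
22 | 1α,2α-dihydroxy-10α-(hydroxymethyl)-4-methyl-9ξ-pivaloyloxydecal-4-en-3-one | C1CC(OC(=O)C(C)(C)C)[C@@]2(CO)C(C1)=C(C)C(=O)[C@H](O)[C@@H]2O | intermediate
23 | 10α-(hydroxymethyl)-1α,2α-isopropylidenedioxy-4-methyl-9ξ-pivaloyloxydecal-4-en-3-one | C1CC(OC(=O)C(C)(C)C)[C@@]2(CO)C(C1)=C(C)C(=O)[C@H](OC(C)(C)O3)[C@@H]23 | intermediate
24 | 10α-[(tert-butyldiphenylsilyloxy)methyl]-1α,2α-isopropylidenedioxy-4-methyl-9ξ-pivaloyloxydecal-4-en-3-one | C1CC(OC(=O)C(C)(C)C)[C@@]2(CO[Si](c4ccccc4)(c5ccccc5)C(C)(C)C)C(C1)=C(C)C(=O)[C@H](OC(C)(C)O3)[C@@H]23 | intermediate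
25 | 10α-[(tert-butyldiphenylsilyloxy)methyl]-1α,2α-isopropylidenedioxy-4-methyl-9ξ-pivaloyloxydecal-4-en-3α-ol | C1CC(OC(=O)C(C)(C)C)[C@@]2(CO[Si](c4ccccc4)(c5ccccc5)C(C)(C)C)C(C1)=C(C)[C@H](O)[C@H](OC(C)(C)O3)[C@@H]23 | intermediate
26 | 10α-[(tert-butyldiphenylsilyloxy)methyl]-1α,2α-isopropylidenedioxy-4-methyl-9ξ-pivaloyloxydecal-4-en-3α-yl formate | C1CC(OC(=O)C(C)(C)C)[C@@]2(CO[Si](c4ccccc4)(c5ccccc5)C(C)(C)C)C(C1)=C(C)[C@H](OC=O)[C@H](OC(C)(C)O3)[C@@H]23 | intermediate
27 | trans-fused 10α-[(tert-butyldiphenylsilyloxy)methyl]-1α,2α-isopropylidenedioxy-4-methyl-5β-H-decal-3-en-9ξ-yl pivalate | C1CC(OC(=O)C(C)(C)C)[C@@]2(CO[Si](c4ccccc4)(c5ccccc5)C(C)(C)C)[C@H](C1)C(C)=C[C@H](OC(C)(C)O3)[C@@H]23 | intermediate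
28 | 10α-[(tert-butyldiphenylsilyloxy)methyl]-1α,2α-isopropylidenedioxy-4-methyl-5β-H-decal-3-en-9ξ-ol | C1CC(O)[C@@]2(CO[Si](c4ccccc4)(c5ccccc5)C(C)(C)C)[C@H](C1)C(C)=C[C@H](OC(C)(C)O3)[C@@H]23 | intermediate
29 | 10α-[(tert-butyldiphenylsilyloxy)methyl]-1α,2α-isopropylidenedioxy-4-methyl-5β-H-decal-3-en-9-one | C1CC(=O)[C@@]2(CO[Si](c4ccccc4)(c5ccccc5)C(C)(C)C)[C@H](C1)C(C)=C[C@H](OC(C)(C)O3)[C@@H]23 | intermediate
30 | 10α-[(tert-butyldiphenylsilyloxy)methyl]-1α,2α-isopropylidenedioxy-4-methyl-9-(trimethylsilyloxy)-5β-H-decala-3,8-diene | C1C=C(O[Si](C)(C)C)[C@@]2(CO[Si](c4ccccc4)(c5ccccc5)C(C)(C)C)[C@H](C1)C(C)=C[C@H](OC(C)(C)O3)[C@@H]23 | intermediate (not isolated)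
31 | 10α-[(tert-butyldiphenylsilyloxy)methyl]-1α,2α-isopropylidenedioxy-4-methyl-5β-H-decala-3,7-dien-9-one | C1=CC(=O)[C@@]2(CO[Si](c4ccccc4)(c5ccccc5)C(C)(C)C)[C@H](C1)C(C)=C[C@H](OC(C)(C)O3)[C@@H]23 | intermediate
32 | 10α-[(tert-butyldiphenylsilyloxy)methyl]-7β-isopropenyl-1α,2α-isopropylidenedioxy-4-methyl-5β-H-decal-3-en-9-one | C=C(C)[C@@H]1CC(=O)[C@@]2(CO[Si](c4ccccc4)(c5ccccc5)C(C)(C)C)[C@H](C1)C(C)=C[C@H](OC(C)(C)O3)[C@@H]23 | intermediate
33 | 10α-[(tert-butyldiphenylsilyloxy)methyl]-7β-isopropenyl-1α,2α-isopropylidenedioxy-4-methyl-5β-H-decal-3-en-9β-ol | C=C(C)[C@@H]1C[C@H](O)[C@@]2(CO[Si](c4ccccc4)(c5ccccc5)C(C)(C)C)[C@H](C1)C(C)=C[C@H](OC(C)(C)O3)[C@@H]23 | intermediate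
34 | 10α-[(tert-butyldiphenylsilyloxy)methyl]-7β-isopropenyl-1α,2α-isopropylidenedioxy-4-methyl-5β-H-decal-3-en-9β-yl acetate | C=C(C)[C@@H]1C[C@H](OC(C)=O)[C@@]2(CO[Si](c4ccccc4)(c5ccccc5)C(C)(C)C)[C@H](C1)C(C)=C[C@H](OC(C)(C)O3)[C@@H]23 | intermediate
35 | 9β-acetoxy-10α-[(tert-butyldiphenylsilyloxy)methyl]-7β-isopropenyl-4-methyl-5β-H-decal-3-ene-1α,2α-diol | C=C(C)[C@@H]1C[C@H](OC(C)=O)[C@@]2(CO[Si](c4ccccc4)(c5ccccc5)C(C)(C)C)[C@H](C1)C(C)=C[C@H](O)[C@@H]2O | intermediate
36 | 1α,2α-(1-methoxyethylidene) orthoacetate of 35 | C=C(C)[C@@H]1C[C@H](OC(C)=O)[C@@]2(CO[Si](c4ccccc4)(c5ccccc5)C(C)(C)C)[C@H](C1)C(C)=C[C@H](OC(C)(OC)O3)[C@@H]23 | intermediate (not isolated)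
37 | 2α,9β-diacetoxy-10α-[(tert-butyldiphenylsilyloxy)methyl]-7β-isopropenyl-4-methyl-5β-H-decal-3-en-1α-ol | C=C(C)[C@@H]1C[C@H](OC(C)=O)[C@@]2(CO[Si](c4ccccc4)(c5ccccc5)C(C)(C)C)[C@H](C1)C(C)=C[C@H](OC(C)=O)[C@@H]2O | intermediate
38 | 2α,9β-diacetoxy-10α-[(tert-butyldiphenylsilyloxy)methyl]-7β-isopropenyl-4-methyl-5β-H-decal-3-en-1α-yl 3-methylbut-2-enoate | C=C(C)[C@@H]1C[C@H](OC(C)=O)[C@@]2(CO[Si](c4ccccc4)(c5ccccc5)C(C)(C)C)[C@H](C1)C(C)=C[C@H](OC(C)=O)[C@@H]2OC(=O)C=C(C)C | intermediate
39 | (1R,2S,5R,7S,9S,10S)-2,9-diacetoxy-14-hydroxyeudesma-3,11-dien-1-yl 3-methylbut-2-enoate (CNP0320218.1) | C=C(C)[C@@H]1C[C@H](OC(C)=O)[C@@]2(CO)[C@H](C1)C(C)=C[C@H](OC(C)=O)[C@@H]2OC(=O)C=C(C)C | target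

**Step count and least certain steps**

Total: 29 steps. Longest linear sequence: 29 steps (1 to 39); 2 and 7 are purchased.

Step 6 (key step). The all-carbon tether may give poor discrimination between the two enantiotopic arms, because the precedent is strongest for oxygen tethers. A second risk is attack of base or carbene at the C9 carbonyl with C9–C10 cleavage, driven by aromatisation of the dienone. Fallback, from 6 and back at 15: the same C5–C6 bond is made by enamine catalysis with a one-carbon longer chain.
- Amide 6 is treated with the Grignard reagent of commercial 2-(3-bromopropyl)-1,3-dioxolane to give the homologous ketone F1.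
- Allylic oxidation as in step 4 gives the dienone acetal F2, and hydrolysis as in step 5 gives the keto aldehyde F3.
- 2-[Diphenyl(trimethylsilyloxy)methyl]pyrrolidine of the appropriate hand, with PhCO2H, converts F3 through its enamine into the cis-fused 6-formyl bicycle F4, a known type of desymmetrising intramolecular Michael addition.
- RhCl(PPh3)3 (1.1 equiv, toluene, 110 °C) removes the formyl carbon to give the enone ketone F5.
- NaBH4 under the conditions of step 7 reduces the C9 ketone of F5 to 15.

Step 14. The steric preference of the flat dienone is for attack anti to C14, so delivery by the hydroxyl may not override it fully; the enone alkene is also electron-poor and may react slowly, and 20 can lose formaldehyde if the medium turns basic. Fallback, from 16 and back at 24: the diol is introduced on the cis-fused enone, where the convex face is the α face and substrate control and the hydroxyl act in the same sense.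
- BF3·OEt2 converts 16 into the hydroxy enone F6.
- OsO4 (cat.) with N-methylmorpholine N-oxide gives the 1α,2α-diol F7.
- Acetonide formation gives F8, and silylation as in step 16 gives the silyl ether F9.
- The kinetic enolate of F9 (LiN(i-Pr)2, −78 °C; C4 is the only CH2 next to the ketone) and dimethyl(methylidene)ammonium iodide give the Mannich base F10.
- N-Methylation (MeI) and NaHCO3 give the α-methylene ketone F11 with loss of trimethylamine, and DBU moves the exocyclic double bond into the ring to give 24.

Step 19. Ionisation of the hindered allylic formate next to the C2 oxygen may be slow, hydride may go to C3 instead of C5, or β-hydride elimination may give dienes. Fallback, from 25 and back at 27: Myers reductive transposition. Mitsunobu reaction of 25 with 2-nitrobenzenesulfonylhydrazide (PPh3, diethyl azodicarboxylate, −30 °C) gives with inversion the 3β-sulfonylhydrazine F12. On warming it loses the sulfinic acid to the allylic diazene F13, which transfers hydrogen to C5 on the β face by a retro-ene reaction with loss of N2 and gives 27.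

Step 24. Both faces of the C9 ketone carry an axial neighbour (the C7 isopropenyl group on β, the C14 group on α), so the reaction may be slow or poorly face-selective. Fallback, from 32 and back at 33: hydroxyl-directed reduction. HF·pyridine removes the silyl group of 32 to give the hydroxy ketone F14. Me4N[HB(OAc)3] (MeCN/AcOH, −20 °C) delivers hydride from the C14 oxygen on the α face and gives the 9β,14-diol F15. t-BuPh2SiCl with imidazole silylates the primary hydroxyl selectively and returns 33.

Step 28. Under the basic acylation conditions the acetyl group may migrate from the axial O-2 to the equatorial O-1 before the hindered O-1 is acylated, and the senecioyl unit may deconjugate through a ketene. Fallback, from 35 and back at 38: the order of the two acylations is reversed. Bu2SnO (toluene, reflux) converts 35 into the stannylene acetal F16, which is acylated by 3-methylbut-2-enoyl chloride on the equatorial O-1 to give the 1α-senecioate F17. Acetylation of its axial O-2 (Ac2O, DMAP) gives 38; migration of the senecioate from the equatorial to the axial oxygen is not favoured.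

**Further compounds**

F1 | step 6 | 4-(1,3-dioxolan-2-yl)-1-(1-{[2-(trimethylsilyl)ethoxy]methyl}cyclohexa-2,5-dien-1-yl)butan-1-one | O=C(CCCC1OCCO1)C2(COCC[Si](C)(C)C)C=CCC=C2
F2 | step 6 | 4-[4-(1,3-dioxolan-2-yl)butanoyl]-4-{[2-(trimethylsilyl)ethoxy]methyl}cyclohexa-2,5-dien-1-one | O=C(CCCC1OCCO1)C2(COCC[Si](C)(C)C)C=CC(=O)C=C2
F3 | step 6 | 5-oxo-5-(4-oxo-1-{[2-(trimethylsilyl)ethoxy]methyl}cyclohexa-2,5-dien-1-yl)pentanal | O=CCCCC(=O)C1(COCC[Si](C)(C)C)C=CC(=O)C=C1
F4 | step 6 | cis-fused 6ξ-formyl-10-{[2-(trimethylsilyl)ethoxy]methyl}-5α-H-decal-1-ene-3,9-dione | C1CC(=O)[C@@]2(COCC[Si](C)(C)C)[C@@H](C1C=O)CC(=O)C=C2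
F5 | step 6 | cis-fused 10-{[2-(trimethylsilyl)ethoxy]methyl}-5α-H-decal-1-ene-3,9-dione | C1CC(=O)[C@@]2(COCC[Si](C)(C)C)[C@@H](C1)CC(=O)C=C2
F6 | step 14 | 10-(hydroxymethyl)-9ξ-pivaloyloxy-5α-H-decal-1-en-3-one | C1CC(OC(=O)C(C)(C)C)[C@@]2(CO)[C@@H](C1)CC(=O)C=C2
F7 | step 14 | 1α,2α-dihydroxy-10-(hydroxymethyl)-9ξ-pivaloyloxy-5α-H-decalin-3-one | C1CC(OC(=O)C(C)(C)C)[C@@]2(CO)[C@@H](C1)CC(=O)[C@H](O)[C@@H]2O
F8 | step 14 | 10-(hydroxymethyl)-1α,2α-isopropylidenedioxy-9ξ-pivaloyloxy-5α-H-decalin-3-one | C1CC(OC(=O)C(C)(C)C)[C@@]2(CO)[C@@H](C1)CC(=O)[C@H](OC(C)(C)O3)[C@@H]23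
F9 | step 14 | 10-[(tert-butyldiphenylsilyloxy)methyl]-1α,2α-isopropylidenedioxy-9ξ-pivaloyloxy-5α-H-decalin-3-one | C1CC(OC(=O)C(C)(C)C)[C@@]2(CO[Si](c4ccccc4)(c5ccccc5)C(C)(C)C)[C@@H](C1)CC(=O)[C@H](OC(C)(C)O3)[C@@H]23
F10 | step 14 | 4ξ-[(dimethylamino)methyl] derivative of F9 | C1CC(OC(=O)C(C)(C)C)[C@@]2(CO[Si](c4ccccc4)(c5ccccc5)C(C)(C)C)[C@@H](C1)C(CN(C)C)C(=O)[C@H](OC(C)(C)O3)[C@@H]23
F11 | step 14 | 4-methylidene derivative of F9 | C1CC(OC(=O)C(C)(C)C)[C@@]2(CO[Si](c4ccccc4)(c5ccccc5)C(C)(C)C)[C@@H](C1)C(=C)C(=O)[C@H](OC(C)(C)O3)[C@@H]23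
F12 | step 19 | 3β-[1-(2-nitrophenylsulfonyl)hydrazinyl] analogue of 25 | C1CC(OC(=O)C(C)(C)C)[C@@]2(CO[Si](c4ccccc4)(c5ccccc5)C(C)(C)C)C(C1)=C(C)[C@@H](N(N)S(=O)(=O)c6ccccc6[N+](=O)[O-])[C@H](OC(C)(C)O3)[C@@H]23
F13 | step 19 | 3β-diazenyl analogue of 25 | C1CC(OC(=O)C(C)(C)C)[C@@]2(CO[Si](c4ccccc4)(c5ccccc5)C(C)(C)C)C(C1)=C(C)[C@@H](N=N)[C@H](OC(C)(C)O3)[C@@H]23
F14 | step 24 | 10α-(hydroxymethyl)-7β-isopropenyl-1α,2α-isopropylidenedioxy-4-methyl-5β-H-decal-3-en-9-one | C=C(C)[C@@H]1CC(=O)[C@@]2(CO)[C@H](C1)C(C)=C[C@H](OC(C)(C)O3)[C@@H]23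
F15 | step 24 | 10α-(hydroxymethyl)-7β-isopropenyl-1α,2α-isopropylidenedioxy-4-methyl-5β-H-decal-3-en-9β-ol | C=C(C)[C@@H]1C[C@H](O)[C@@]2(CO)[C@H](C1)C(C)=C[C@H](OC(C)(C)O3)[C@@H]23
F16 | step 28 | 1α,2α-O-dibutylstannylene acetal of 35 | C=C(C)[C@@H]1C[C@H](OC(C)=O)[C@@]2(CO[Si](c4ccccc4)(c5ccccc5)C(C)(C)C)[C@H](C1)C(C)=C[C@H](O[Sn](CCCC)(CCCC)O3)[C@@H]23
F17 | step 28 | 9β-acetoxy-10α-[(tert-butyldiphenylsilyloxy)methyl]-2α-hydroxy-7β-isopropenyl-4-methyl-5β-H-decal-3-en-1α-yl 3-methylbut-2-enoate | C=C(C)[C@@H]1C[C@H](OC(C)=O)[C@@]2(CO[Si](c4ccccc4)(c5ccccc5)C(C)(C)C)[C@H](C1)C(C)=C[C@H](O)[C@@H]2OC(=O)C=C(C)C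
A1 | alternative 1 | 5-[(5E,7E)-8-acetoxy-6-methylocta-5,7-dienoyl]-2,2-dimethyl-4H-1,3-dioxin-4-one | O=C1OC(C)(C)OC=C1C(=O)CCC/C=C(C)/C=C/OC(C)=O
A2 | alternative 1 | trans-fused tricyclic dioxanone Diels–Alder adduct with C9 ketone | C1CC(=O)[C@@]2(C(=O)OC(C)(C)O3)[C@H](C1)C(C)=C[C@H](OC(C)=O)[C@@H]23
A3 | alternative 2 | Se-phenyl selenoester of the C1,C2-acetonide enone with a tetrasubstituted C5=C10 bond | O=C([Se]c1ccccc1)CCCC2=C(CO[Si](C)(C)C(C)(C)C)[C@H]3OC(C)(C)O[C@H]3CC2=O
A4 | alternative 2 | trans-fused 4,9-diketone with quaternary C10 | C1CC(=O)[C@@]2(CO[Si](C)(C)C(C)(C)C)[C@H](C1)C(=O)C[C@H](OC(C)(C)O3)[C@@H]23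
A5 | alternative 3 | 9β-(2-bromoallyloxy) decala-3,6-diene with C1,C2-acetonide and C14 silyl ether | C1C[C@H](OCC(Br)=C)[C@@]2(CO[Si](C)(C)C(C)(C)C)[C@H](C=1)C(C)=C[C@H](OC(C)(C)O3)[C@@H]23
A6 | alternative 3 | C7–C9 bridged methylene oxacycle | C=C4[C@@H]1C[C@H](OC4)[C@@]2(CO[Si](C)(C)C(C)(C)C)[C@H](C1)C(C)=C[C@H](OC(C)(C)O3)[C@@H]23
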